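**Retrosynthetic overview**

1. All six rings are bought intact in apigenin (1), so no ring is constructed. O-benzylation (2) and C-8 iodination (3) prepare the monomer.
2. Disconnection at the 8,8'' axis: Ullmann homocoupling of 3 gives the C2-symmetric hexa-O-benzylcupressuflavone (4).
3. Key disconnection at C-2–H of the flavanone: one of the two equivalent γ-pyrone rings of 4 is reduced 1,4 by a chiral CuH catalyst with one hydride equivalent, via silyl enol ether 5, to the (2S)-flavanone 6. This one step ends the symmetry, removes the cyclic conjugation of that pyrone ring and sets the only stereocentre.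
4. Global debenzylation of 6 gives the target (7).
5. Order of events on the ring system: biaryl bond first, then ring C of one half is converted from flavone to flavanone.

Assumption: the SMILES fixes only C-2 (S) and leaves the 8,8'' biaryl axis undefined, so the target is taken as the (2S) compound with the axis unspecified; 4 is racemic about the axis, and 6 and 7 are obtained as the two (2S) axial diastereomers, separable by HPLC if one is wanted.

**Route**

Step 1
Reactants: 1 apigenin
Product: 2 5,7,4'-tri-O-benzylapigenin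
Conditions: BnBr (4.5 equiv), K2CO3 (6 equiv), n-Bu4NI (cat.), DMF, 80 °C
Reagents that add atoms: benzyl bromide, BrCc1ccccc1
Why: Williamson O-alkylation (SN2) of all three phenoxides; heat and excess halide in DMF are needed to alkylate the chelated 5-OH as well.

Step 2
Reactants: 2 5,7,4'-tri-O-benzylapigenin
Product: 3 8-iodo-5,7,4'-tri-O-benzylapigenin
Conditions: NIS (1.05 equiv), TFA (0.3 equiv), MeCN/CH2Cl2, 0 °C to rt, dark
Reagents that add atoms: N-iodosuccinimide, O=C1CCC(=O)N1I
Why: Electrophilic aromatic iodination; in a fully O-alkylated 5,7-dioxygenated flavone, C-8 (between one alkoxy group and the ring oxygen) reacts ahead of C-6 (between two benzyloxy groups), as is established for the trimethyl ether.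

Step 3
Reactants: 3 8-iodo-5,7,4'-tri-O-benzylapigenin (2 equiv)
Product: 4 hexa-O-benzylcupressuflavone (racemic about the 8,8'' axis)
Conditions: activated Cu powder (6 equiv), DMF, 150 °C, Ar
Reagents that add atoms: none
Why: Ullmann reductive homocoupling of an aryl iodide on copper metal, the classical entry to tetra-ortho-substituted biaryls, with precedent for the 8,8''-biflavone skeleton in the methyl ether series; the axis forms racemic.

Step 4
Reactants: 4 hexa-O-benzylcupressuflavone
Product: 6 (2S)-hexa-O-benzyl-2,3-dihydrocupressuflavone, via silyl enol ether 5 (not isolated)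
Conditions: Cu(OAc)2·H2O (5 mol %), (S)-DTBM-SEGPHOS (5.5 mol %), (EtO)2MeSiH (1.1 equiv), toluene/THF, 0 °C to rt; then 1 M HCl, THF, 0 °C
Reagents that add atoms: none
Why: Proposed new method: ligated CuH delivers hydride 1,4 to one of the two homotopic γ-pyrone rings of C2-symmetric 4, the chiral bisphosphine choosing the face at C-2 and so creating the (2S) centre; the Cu–O enolate is silylated by Si–H σ-bond metathesis to silyl enol ether 5, which regenerates CuH and protects the new ketone from 1,2-reduction and retro-oxa-Michael opening, and cold dilute acid then frees ketone 6; the silane is the limiting reagent (one hydride per molecule of 4), which holds the reaction at mono-reduction, so symmetry and the pyrone's cyclic conjugation are broken in the same event; closest known reaction type: CuH/DTBM-SEGPHOS asymmetric conjugate reduction (1,4-hydrosilylation) of β,β-disubstituted cyclic enones and 2-alkylchromones.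

Step 5
Reactants: 6 (2S)-hexa-O-benzyl-2,3-dihydrocupressuflavone
Product: 7 (2S)-2,3-dihydrocupressuflavone (target)
Conditions: H2 (1 atm), 10% Pd/C, THF/MeOH 1:1, rt
Reagents that add atoms: none
Why: Hydrogenolysis of the six benzylic C–O bonds under neutral conditions avoids the acid- or base-mediated ring opening to the chalcone that would racemise C-2; the flavone C=C bond and the aryl ketones reduce much more slowly at 1 atm, and the reaction is stopped once the ethers are gone.

**Compound list**

1 | apigenin, 5,7-dihydroxy-2-(4-hydroxyphenyl)-4H-chromen-4-one | O=c1cc(-c2ccc(O)cc2)oc2cc(O)cc(O)c12 | starting material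

2 | 5,7,4'-tri-O-benzylapigenin, 5,7-bis(benzyloxy)-2-[4-(benzyloxy)phenyl]-4H-chromen-4-one | O=c1cc(-c2ccc(OCc3ccccc3)cc2)oc2cc(OCc3ccccc3)cc(OCc3ccccc3)c12 | intermediate

3 | 8-iodo-5,7,4'-tri-O-benzylapigenin, 5,7-bis(benzyloxy)-2-[4-(benzyloxy)phenyl]-8-iodo-4H-chromen-4-one | O=c1cc(-c2ccc(OCc3ccccc3)cc2)oc2c(I)c(OCc3ccccc3)cc(OCc3ccccc3)c12 | intermediate

4 | hexa-O-benzylcupressuflavone, 5,5'',7,7''-tetrakis(benzyloxy)-2,2''-bis[4-(benzyloxy)phenyl]-8,8''-bi(4H-chromen-4-one), racemic about the axis | O=c1cc(-c2ccc(OCc3ccccc3)cc2)oc2c(-c3c(OCc4ccccc4)cc(OCc4ccccc4)c4c(=O)cc(-c5ccc(OCc6ccccc6)cc5)oc34)c(OCc3ccccc3)cc(OCc3ccccc3)c12 | intermediate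

5 | silyl enol ether of 6: 8-{(2S)-5,7-bis(benzyloxy)-2-[4-(benzyloxy)phenyl]-4-{[diethoxy(methyl)silyl]oxy}-2H-chromen-8-yl}-5,7-bis(benzyloxy)-2-[4-(benzyloxy)phenyl]-4H-chromen-4-one | CCO[Si](C)(OCC)OC1=C[C@@H](c2ccc(OCc3ccccc3)cc2)Oc2c1c(OCc1ccccc1)cc(OCc1ccccc1)c2-c1c(OCc2ccccc2)cc(OCc2ccccc2)c2c(=O)cc(-c3ccc(OCc4ccccc4)cc3)oc12 | intermediate

6 | (2S)-hexa-O-benzyl-2,3-dihydrocupressuflavone, (2S)-5,7-bis(benzyloxy)-8-{5,7-bis(benzyloxy)-2-[4-(benzyloxy)phenyl]-4-oxo-4H-chromen-8-yl}-2-[4-(benzyloxy)phenyl]-2,3-dihydro-4H-chromen-4-one | O=C1C[C@@H](c2ccc(OCc3ccccc3)cc2)Oc2c1c(OCc1ccccc1)cc(OCc1ccccc1)c2-c1c(OCc2ccccc2)cc(OCc2ccccc2)c2c(=O)cc(-c3ccc(OCc4ccccc4)cc3)oc12 | intermediate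

7 | (2S)-2,3-dihydrocupressuflavone, (2S)-8-[5,7-dihydroxy-2-(4-hydroxyphenyl)-4-oxo-4H-chromen-8-yl]-5,7-dihydroxy-2-(4-hydroxyphenyl)-2,3-dihydro-4H-chromen-4-one | O=C1C[C@@H](c2ccc(O)cc2)Oc2c1c(O)cc(O)c2-c1c(O)cc(O)c2c(=O)cc(-c3ccc(O)cc3)oc12 | target

**Totals**

Total step count: 5. Longest linear sequence: 5 (fully linear from apigenin).

**Three steps most likely to fail**

Step 4 (most risky). The electron-rich 2-aryl pyrone may be a poor acceptor for ligated CuH, and the ee may be modest. Mono-selectivity is only statistical, so about half of the material is expected as 6, with recovered 4 recycled. The ligand enantiomer was chosen by analogy with CuH reductions of β-substituted cyclic enones; the sense must be confirmed on the first batch of 6 (flavanone Cotton effect), and the antipodal ligand used if it is opposite. Fallback, from 4 back to 6: 4 is treated with LiBH(s-Bu)3 (1.0 equiv, THF, −78 °C), a bulky borohydride that adds 1,4 to chromones, to give the lithium enolate F1 (not isolated). An AcOH quench at −78 °C gives the C-2-racemic mono-flavanone F2. Preparative chromatography on a chiral stationary phase (amylose tris(3,5-dimethylphenylcarbamate)) then collects the (2S) isomers, which are 6.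

Step 3. The coupling makes a tetra-ortho-substituted biaryl, and protodeiodination back to 2 competes. Fallback, from 3 back to 4: half of 3 is converted by Miyaura borylation (B2pin2, PdCl2(dppf), KOAc, dioxane, 90 °C) into the 8-pinacolboronate F3. Suzuki–Miyaura coupling of F3 with the other half of 3 (Pd(OAc)2, SPhos, K3PO4, toluene/H2O, 100 °C) gives 4.

Step 5. Six hydrogenolyses must be completed on a poorly soluble substrate that also carries a reducible flavone C=C bond and a benzylic C-2–O bond. Fallback, from 4 back to 7, moving the debenzylation in front of the key step: BCl3/pentamethylbenzene (CH2Cl2, −78 °C) removes all six benzyl groups from 4, where there is no stereocentre or flavanone to damage, giving cupressuflavone F4. TBSOTf/2,6-lutidine (CH2Cl2) gives the hexakis(tert-butyldimethylsilyl) ether F5. The same desymmetrising CuH reduction as in step 4 gives the silyl enol ether F6 (not isolated). KHF2 in MeOH at rt then removes the enol silyl group and the six aryl silyl ethers in one non-reductive, weakly acidic operation to give 7.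

**Further compounds**

F1 | step 4 | lithium enolate of the C-2-racemic mono-reduced hexabenzyl ether | [Li+].[O-]C1=CC(c2ccc(OCc3ccccc3)cc2)Oc2c1c(OCc1ccccc1)cc(OCc1ccccc1)c2-c1c(OCc2ccccc2)cc(OCc2ccccc2)c2c(=O)cc(-c3ccc(OCc4ccccc4)cc3)oc12

F2 | step 4 | hexa-O-benzyl-2,3-dihydrocupressuflavone, racemic at C-2 | O=C1CC(c2ccc(OCc3ccccc3)cc2)Oc2c1c(OCc1ccccc1)cc(OCc1ccccc1)c2-c1c(OCc2ccccc2)cc(OCc2ccccc2)c2c(=O)cc(-c3ccc(OCc4ccccc4)cc3)oc12

F3 | step 3 | 5,7-bis(benzyloxy)-2-[4-(benzyloxy)phenyl]-8-(4,4,5,5-tetramethyl-1,3,2-dioxaborolan-2-yl)-4H-chromen-4-one | O=c1cc(-c2ccc(OCc3ccccc3)cc2)oc2c(B3OC(C)(C)C(C)(C)O3)c(OCc3ccccc3)cc(OCc3ccccc3)c12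

F4 | step 5 | cupressuflavone (8,8''-biapigenin) | O=c1cc(-c2ccc(O)cc2)oc2c(-c3c(O)cc(O)c4c(=O)cc(-c5ccc(O)cc5)oc34)c(O)cc(O)c12

F5 | step 5 | hexakis-O-(tert-butyldimethylsilyl)cupressuflavone | O=c1cc(-c2ccc(O[Si](C)(C)C(C)(C)C)cc2)oc2c(-c3c(O[Si](C)(C)C(C)(C)C)cc(O[Si](C)(C)C(C)(C)C)c4c(=O)cc(-c5ccc(O[Si](C)(C)C(C)(C)C)cc5)oc34)c(O[Si](C)(C)C(C)(C)C)cc(O[Si](C)(C)C(C)(C)C)c12

F6 | step 5 | (2S)-4-O-[diethoxy(methyl)silyl] enol ether of mono-reduced F5 | CCO[Si](C)(OCC)OC1=C[C@@H](c2ccc(O[Si](C)(C)C(C)(C)C)cc2)Oc2c1c(O[Si](C)(C)C(C)(C)C)cc(O[Si](C)(C)C(C)(C)C)c2-c1c(O[Si](C)(C)C(C)(C)C)cc(O[Si](C)(C)C(C)(C)C)c2c(=O)cc(-c3ccc(O[Si](C)(C)C(C)(C)C)cc3)oc12
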